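The plan removes ring A (C3a, C4, C5, C6, C7, C7a) and keeps the five-membered ring. O1, C2, C3, C3a and C7a are the ring atoms of a γ-aryl paraconic lactone if C7a is read as its carbonyl carbon, and the key step exploits this feature. C2 and C3 are therefore set on a butyrolactone by an auxiliary aldol. The precursor is the bis(silyloxy)diene of the α-acetyl lactone: a 2-silyloxy-4,5-dihydrofuran carrying a 1-silyloxyvinyl group at C3a. One [4+2] addition of but-3-yn-2-one forms C5–C6 and C7–C7a. Silanol loss then aromatizes ring A, leaving a C4 phenol for the later Heck coupling and a C7 acetyl group as latent hydroxyl.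

Key step: step 7

Atom labels: the dihydrobenzofuran numbering of the target is used in all comments, including for the lactones. There C7a is the lactone C=O, C3a its α-carbon, C4 the acetyl C=O and C5 the acetyl CH3.

Assumption: C3a of the α-acetyl lactone is keto–enol labile and is drawn as the all-trans isomer, and C7a of the cycloadduct is left undefined; both centres vanish in the next operation.

Design choices:
- **Silyl groups.** The diene carries TBS instead of trimethylsilyl groups. The Si–O bond at C7a must outlast the C7a–O bond, because early desilylation gives a hemiketal that opens the five-membered ring.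
- **Order of oxidation.** The C7 acetyl is oxidized directly after the key step, while the para C4 hydroxyl assists aryl migration and no alkene or triflate is present.
- **Aryl acetate.** The acetate formed in that oxidation gets its own mild cleavage step before the Lewis-acid step.
- **Base strength.** Once ring A is aromatic, C3–H is benzylic, α to an ester and β to the leaving group O1. No base stronger than an amine or acetate is used from then on.

Abbreviations: Bn benzyl, TBS tert-butyldimethylsilyl, Tf trifluoromethanesulfonyl, dppp 1,3-bis(diphenylphosphino)propane, mCPBA 3-chloroperoxybenzoic acid, PPTS pyridinium 4-toluenesulfonate.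

Step 1
Reactants: 1 (S)-4-benzyl-1,3-oxazolidin-2-one; 2 methyl 4-chloro-4-oxobutanoate
Product: 3 methyl 4-[(4S)-4-benzyl-2-oxo-1,3-oxazolidin-3-yl]-4-oxobutanoate
Conditions: n-BuLi (1.0 equiv), THF, −78 °C; then 2, −78 → 0 °C
Reagents that add atoms: none
Why: N-acylation of the lithiated oxazolidinone by the acid chloride (nucleophilic acyl substitution) is fast at low temperature and leaves the methyl ester untouched.

Step 2
Reactants: 3 methyl 4-[(4S)-4-benzyl-2-oxo-1,3-oxazolidin-3-yl]-4-oxobutanoate; 4 3,4-bis(benzyloxy)benzaldehyde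
Product: 6 (4S)-4-benzyl-3-{[(2S,3S)-2-[3,4-bis(benzyloxy)phenyl]-5-oxooxolan-3-yl]carbonyl}-1,3-oxazolidin-2-one, via syn-aldol adduct 5 (not isolated)
Conditions: Bu2BOTf (1.15 equiv), iPr2NEt (1.3 equiv), CH2Cl2, 0 °C; 4, −78 → 0 °C; pH 7 buffer, MeOH, 30 % H2O2, 0 °C; crude with PPTS (cat.), CH2Cl2, rt
Reagents that add atoms: none
Why: In this Evans syn aldol reaction only the imide side is enolized to the Z boron enolate, the chair-like transition state with one face blocked by the auxiliary benzyl group sets C3 (S) and C2 (S) together, and lactonization of γ-hydroxy ester 5 turns the syn aldol relationship into the trans ring relationship.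

Step 3
Reactants: 6 (4S)-4-benzyl-3-{[(2S,3S)-2-[3,4-bis(benzyloxy)phenyl]-5-oxooxolan-3-yl]carbonyl}-1,3-oxazolidin-2-one
Product: 7 (2S,3S)-2-[3,4-bis(benzyloxy)phenyl]-5-oxooxolane-3-carboxylic acid
Conditions: LiOH, 30 % H2O2, THF/H2O, 0 °C; Na2SO3; HCl to pH 2
Reagents that add atoms: hydrogen peroxide (acting as LiOOH), OO
Why: Hydroperoxide attacks the exocyclic imide carbonyl in preference to the ring carbamate (standard LiOOH auxiliary cleavage), any transient lactone opening is reversed on acidification with retention at C2, and no stereocentre is touched.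

Step 4
Reactants: 7 (2S,3S)-2-[3,4-bis(benzyloxy)phenyl]-5-oxooxolane-3-carboxylic acid
Product: 8 tert-butyl (2S,3S)-2-[3,4-bis(benzyloxy)phenyl]-5-oxooxolane-3-carboxylate
Conditions: tert-butyl 2,2,2-trichloroacetimidate (2 equiv), CH2Cl2/cyclohexane, rt
Reagents that add atoms: tert-butyl 2,2,2-trichloroacetimidate, CC(C)(C)OC(=N)C(Cl)(Cl)Cl
Why: O-alkylation of the carboxylic acid by the imidate (tert-butyl cation transfer) runs under almost neutral conditions that spare the ionizable benzylic C2–O1 bond, and the bulky ester later shields C3–H from bases.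

Step 5
Reactants: 8 tert-butyl (2S,3S)-2-[3,4-bis(benzyloxy)phenyl]-5-oxooxolane-3-carboxylate; 9 N-methoxy-N-methylacetamide
Product: 10 tert-butyl (2S,3S,4R)-4-acetyl-2-[3,4-bis(benzyloxy)phenyl]-5-oxooxolane-3-carboxylate
Conditions: LiN(SiMe3)2 (1.1 equiv), THF, −78 °C; 9 (2 equiv), −78 → −20 °C; AcOH quench at −78 °C
Reagents that add atoms: none
Why: In this crossed Claisen-type acylation, kinetic deprotonation takes the less hindered and more acidic lactone CH2 (C3a) rather than the tertiary C3–H, the N-methoxy amide holds the adduct as a chelated tetrahedral lithium alkoxide so that the acidic β-keto lactone appears only on quench, and the new C3a centre is labile and irrelevant.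

Step 6
Reactants: 10 tert-butyl (2S,3S,4R)-4-acetyl-2-[3,4-bis(benzyloxy)phenyl]-5-oxooxolane-3-carboxylate
Product: 11 tert-butyl (2S,3S)-2-[3,4-bis(benzyloxy)phenyl]-5-[(tert-butyldimethylsilyl)oxy]-4-{1-[(tert-butyldimethylsilyl)oxy]ethenyl}-2,3-dihydrofuran-3-carboxylate
Conditions: TBSOTf (2.4 equiv), Et3N (4 equiv), CH2Cl2, 0 °C → rt; pentane, cold aq NaHCO3 wash; used without chromatography
Reagents that add atoms: tert-butyldimethylsilyl trifluoromethanesulfonate, CC(C)(C)[Si](C)(C)OS(=O)(=O)C(F)(F)F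
Why: Soft enolization with a silyl triflate and a tertiary amine (the known double silylation of 1,3-dicarbonyl compounds) first silylates the enolized β-dicarbonyl unit and then removes a proton from the C5 methyl group, so no strong base ever meets C3–H and C2 and C3 stay untouched.

Step 7
Reactants: 11 tert-butyl (2S,3S)-2-[3,4-bis(benzyloxy)phenyl]-5-[(tert-butyldimethylsilyl)oxy]-4-{1-[(tert-butyldimethylsilyl)oxy]ethenyl}-2,3-dihydrofuran-3-carboxylate; 12 but-3-yn-2-one
Product: 15 tert-butyl (2S,3S)-7-acetyl-2-[3,4-bis(benzyloxy)phenyl]-4-hydroxy-2,3-dihydrobenzofuran-3-carboxylate, via cycloadduct ketal 13 (not isolated), via C4 silyl ether 14 (not isolated)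
Conditions: 12 (2 equiv), iPr2NEt (1 equiv), PhMe, rt → 60 °C, strictly aprotic until ring A is aromatic; then Bu4NF/AcOH (1:1), THF, 0 °C
Reagents that add atoms: none
Why: The diene, pushed by three oxygen donors, adds to the ynone in a strongly asynchronous normal-demand [4+2] cycloaddition in which the CH2 terminus C5 bonds first to the unsubstituted alkyne carbon C6 and the developing allenolate carbon C7 then closes onto the dioxocarbenium-like C7a, giving cyclohexa-1,4-diene 13; amine-assisted 1,4-elimination of C5–H and the C7a silyloxy group makes ring A aromatic (14), and buffered fluoride frees the C4 phenol. The closest known reaction type is the Diels–Alder benzannulation of acyclic 1-alkoxy-1,3-bis(silyloxy)buta-1,3-dienes with acetylenic ketones and esters followed by eliminative aromatization. Ring A is the only ring closed, by intermolecular [4+2] annulation across the C3a–C7a edge of the existing five-membered ring. No lasting stereocentre is created, since C7a is stereogenic only in 13 and is flattened on aromatization, while C2 and C3 take part in no bond change and meet no base stronger than a hindered tertiary amine. Regioselectivity (acetyl at C7 next to O1, oxygen at C4) follows from the match between the most nucleophilic diene terminus C5 and the electrophilic β-carbon of the ynone. Aromatization must break the exocyclic C7a–OSi bond and not C7a–O1, which the substrate secures because the five-membered ring holds C7a–O1 near the plane of the flanking π bonds whereas the exocyclic bond stands almost perpendicular to it and overlaps with them, because silanolate is the better leaving group in an elimination started at the C5–H that the C7 acetyl acidifies, and because the bulky hydrolysis-resistant TBS group resists the desilylation or oxygen-to-oxygen silyl shift that would turn C7a into a carbonyl and open the ring.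

Step 8
Reactants: 15 tert-butyl (2S,3S)-7-acetyl-2-[3,4-bis(benzyloxy)phenyl]-4-hydroxy-2,3-dihydrobenzofuran-3-carboxylate
Product: 16 tert-butyl (2S,3S)-7-acetoxy-2-[3,4-bis(benzyloxy)phenyl]-4-hydroxy-2,3-dihydrobenzofuran-3-carboxylate
Conditions: mCPBA (1.5 equiv), CH2Cl2, 0 °C → rt; aq Na2S2O3/NaHCO3 wash
Reagents that add atoms: 3-chloroperoxybenzoic acid, O=C(OO)c1cccc(Cl)c1
Why: In this Baeyer–Villiger oxidation the aryl group migrates in preference to methyl because C7 has an ortho alkoxy (O1) and a para hydroxy (C4) donor, as in the peracid conversion of 4-hydroxyacetophenones into hydroquinone monoacetates, and no alkene or electron-withdrawing triflate is yet present.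

Step 9
Reactants: 16 tert-butyl (2S,3S)-7-acetoxy-2-[3,4-bis(benzyloxy)phenyl]-4-hydroxy-2,3-dihydrobenzofuran-3-carboxylate
Product: 17 tert-butyl (2S,3S)-7-acetoxy-2-[3,4-bis(benzyloxy)phenyl]-4-[(trifluoromethylsulfonyl)oxy]-2,3-dihydrobenzofuran-3-carboxylate
Conditions: Tf2O (1.2 equiv), pyridine (3 equiv), CH2Cl2, −20 → 0 °C
Reagents that add atoms: trifluoromethanesulfonic anhydride, O=S(=O)(OS(=O)(=O)C(F)(F)F)C(F)(F)F
Why: O-sulfonylation of the only free phenol under pyridine buffering gives the aryl triflate needed for oxidative addition, and the aryl acetate, tert-butyl ester and benzyl ethers are inert.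

Step 10
Reactants: 18 (R)-danshensu, (2R)-3-(3,4-dihydroxyphenyl)-2-hydroxypropanoic acid
Product: 19 methyl (2R)-3-(3,4-dihydroxyphenyl)-2-hydroxypropanoate
Conditions: MeOH, H2SO4 (cat.), reflux, Ar
Reagents that add atoms: methanol, CO
Why: Fischer esterification touches only the carboxyl group, so the (R) carbinol centre from the chiral pool is retained.

Step 11
Reactants: 19 methyl (2R)-3-(3,4-dihydroxyphenyl)-2-hydroxypropanoate
Product: 20 methyl (2R)-3-[3,4-bis(benzyloxy)phenyl]-2-hydroxypropanoate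
Conditions: BnBr (2.2 equiv), K2CO3 (2.5 equiv), acetone, 50 °C
Reagents that add atoms: benzyl bromide, BrCc1ccccc1
Why: Williamson etherification with a carbonate base alkylates only the acidic catechol hydroxyls, leaving the secondary alcohol free and the α-centre configurationally intact.

Step 12
Reactants: 20 methyl (2R)-3-[3,4-bis(benzyloxy)phenyl]-2-hydroxypropanoate; 21 acryloyl chloride
Product: 22 methyl (2R)-2-(acryloyloxy)-3-[3,4-bis(benzyloxy)phenyl]propanoate
Conditions: 21 (1.3 equiv), Et3N (1.6 equiv), CH2Cl2, −20 → 0 °C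
Reagents that add atoms: none
Why: O-acylation of the secondary alcohol by the acid chloride forms the ester without breaking any bond at the stereocentre.

Step 13
Reactants: 17 tert-butyl (2S,3S)-7-acetoxy-2-[3,4-bis(benzyloxy)phenyl]-4-[(trifluoromethylsulfonyl)oxy]-2,3-dihydrobenzofuran-3-carboxylate; 22 methyl (2R)-2-(acryloyloxy)-3-[3,4-bis(benzyloxy)phenyl]propanoate
Product: 23 tert-butyl (2S,3S)-7-acetoxy-2-[3,4-bis(benzyloxy)phenyl]-4-[(E)-3-{[(2R)-3-[3,4-bis(benzyloxy)phenyl]-1-methoxy-1-oxopropan-2-yl]oxy}-3-oxoprop-1-enyl]-2,3-dihydrobenzofuran-3-carboxylate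
Conditions: Pd(OAc)2 (10 mol %), dppp (12 mol %), NaOAc (2 equiv), 22 (1.5 equiv), DMF, 80 °C
Reagents that add atoms: none
Why: In this Mizoroki–Heck reaction zerovalent palladium formed in situ inserts into the C4–OTf bond, syn carbopalladation at the unsubstituted acrylate terminus and syn β-hydride elimination give the E-cinnamate, and the weak acetate base avoids β-elimination of O1 through C3–H.

Step 14
Reactants: 23 tert-butyl (2S,3S)-7-acetoxy-2-[3,4-bis(benzyloxy)phenyl]-4-[(E)-3-{[(2R)-3-[3,4-bis(benzyloxy)phenyl]-1-methoxy-1-oxopropan-2-yl]oxy}-3-oxoprop-1-enyl]-2,3-dihydrobenzofuran-3-carboxylate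
Product: 24 tert-butyl (2S,3S)-2-[3,4-bis(benzyloxy)phenyl]-4-[(E)-3-{[(2R)-3-[3,4-bis(benzyloxy)phenyl]-1-methoxy-1-oxopropan-2-yl]oxy}-3-oxoprop-1-enyl]-7-hydroxy-2,3-dihydrobenzofuran-3-carboxylate
Conditions: pyrrolidine (1.5 equiv), CH2Cl2, 0 °C
Reagents that add atoms: none
Why: Chemoselective aminolysis works because the aryl acetate, with its phenoxide leaving group, is far more electrophilic than the methyl, tert-butyl and cinnamate esters, so a secondary amine at 0 °C removes it alone.

Step 15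
Reactants: 24 tert-butyl (2S,3S)-2-[3,4-bis(benzyloxy)phenyl]-4-[(E)-3-{[(2R)-3-[3,4-bis(benzyloxy)phenyl]-1-methoxy-1-oxopropan-2-yl]oxy}-3-oxoprop-1-enyl]-7-hydroxy-2,3-dihydrobenzofuran-3-carboxylate
Product: 25 CNP0120702.1, (2S,3S)-2-(3,4-dihydroxyphenyl)-4-[(E)-3-{[(2R)-3-(3,4-dihydroxyphenyl)-1-methoxy-1-oxopropan-2-yl]oxy}-3-oxoprop-1-enyl]-7-hydroxy-2,3-dihydrobenzofuran-3-carboxylic acid
Conditions: BCl3 (12 equiv), C6HMe5 (15 equiv), CH2Cl2, −78 → −10 °C; aq THF quench; reversed-phase chromatography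
Reagents that add atoms: none
Why: In this Lewis-acid dealkylation with a non-basic cation scavenger, BCl3 activates the four aryl benzyl ethers and the tert-butyl ester, pentamethylbenzene captures the benzyl cations irreversibly, the alkene, methyl ester and cinnamate ester are inert at low temperature, and fast chelation of boron by the ring C catechol oxygens lowers the donor power of that ring so that O1–C2 and both ring stereocentres should persist.

Compound list
1 | (S)-4-benzyl-1,3-oxazolidin-2-one | O=C1N[C@@H](Cc2ccccc2)CO1 | starting material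
2 | methyl 4-chloro-4-oxobutanoate | COC(=O)CCC(=O)Cl | starting material
3 | methyl 4-[(4S)-4-benzyl-2-oxo-1,3-oxazolidin-3-yl]-4-oxobutanoate | COC(=O)CCC(=O)N1[C@@H](Cc2ccccc2)COC1=O | intermediate
4 | 3,4-bis(benzyloxy)benzaldehyde | O=Cc1ccc(OCc2ccccc2)c(OCc2ccccc2)c1 | starting material
5 | methyl (3S)-3-{(S)-[3,4-bis(benzyloxy)phenyl](hydroxy)methyl}-4-[(4S)-4-benzyl-2-oxo-1,3-oxazolidin-3-yl]-4-oxobutanoate (syn-aldol adduct, not isolated) | O=C1OC[C@H](Cc2ccccc2)N1C(=O)[C@@H](CC(=O)OC)[C@H](O)c1ccc(OCc2ccccc2)c(OCc2ccccc2)c1 | intermediate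
6 | (4S)-4-benzyl-3-{[(2S,3S)-2-[3,4-bis(benzyloxy)phenyl]-5-oxooxolan-3-yl]carbonyl}-1,3-oxazolidin-2-one | O=C1OC[C@H](Cc2ccccc2)N1C(=O)[C@H]1CC(=O)O[C@@H]1c1ccc(OCc2ccccc2)c(OCc2ccccc2)c1 | intermediate
7 | (2S,3S)-2-[3,4-bis(benzyloxy)phenyl]-5-oxooxolane-3-carboxylic acid | OC(=O)[C@H]1CC(=O)O[C@@H]1c1ccc(OCc2ccccc2)c(OCc2ccccc2)c1 | intermediate
8 | tert-butyl (2S,3S)-2-[3,4-bis(benzyloxy)phenyl]-5-oxooxolane-3-carboxylate | CC(C)(C)OC(=O)[C@H]1CC(=O)O[C@@H]1c1ccc(OCc2ccccc2)c(OCc2ccccc2)c1 | intermediate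
9 | N-methoxy-N-methylacetamide | CON(C)C(C)=O | starting material
10 | tert-butyl (2S,3S,4R)-4-acetyl-2-[3,4-bis(benzyloxy)phenyl]-5-oxooxolane-3-carboxylate | CC(=O)[C@@H]1C(=O)O[C@H](c2ccc(OCc3ccccc3)c(OCc3ccccc3)c2)[C@H]1C(=O)OC(C)(C)C | intermediate
11 | tert-butyl (2S,3S)-2-[3,4-bis(benzyloxy)phenyl]-5-[(tert-butyldimethylsilyl)oxy]-4-{1-[(tert-butyldimethylsilyl)oxy]ethenyl}-2,3-dihydrofuran-3-carboxylate | CC(C)(C)[Si](C)(C)OC1=C(C(=C)O[Si](C)(C)C(C)(C)C)[C@H](C(=O)OC(C)(C)C)[C@@H](c2ccc(OCc3ccccc3)c(OCc3ccccc3)c2)O1 | intermediate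
12 | but-3-yn-2-one | C#CC(C)=O | starting material
13 | tert-butyl (2S,3S)-7-acetyl-2-[3,4-bis(benzyloxy)phenyl]-4,7a-bis[(tert-butyldimethylsilyl)oxy]-2,3,5,7a-tetrahydrobenzofuran-3-carboxylate (cycloadduct ketal, C7a undefined, not isolated) | CC(=O)C1=CCC(O[Si](C)(C)C(C)(C)C)=C2[C@H](C(=O)OC(C)(C)C)[C@@H](c3ccc(OCc4ccccc4)c(OCc4ccccc4)c3)OC12O[Si](C)(C)C(C)(C)C | intermediate
14 | tert-butyl (2S,3S)-7-acetyl-2-[3,4-bis(benzyloxy)phenyl]-4-[(tert-butyldimethylsilyl)oxy]-2,3-dihydrobenzofuran-3-carboxylate (C4 silyl ether, not isolated) | CC(C)(C)[Si](C)(C)Oc1ccc(C(C)=O)c2c1[C@H](C(=O)OC(C)(C)C)[C@@H](c1ccc(OCc3ccccc3)c(OCc3ccccc3)c1)O2 | intermediate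
15 | tert-butyl (2S,3S)-7-acetyl-2-[3,4-bis(benzyloxy)phenyl]-4-hydroxy-2,3-dihydrobenzofuran-3-carboxylate | Oc1ccc(C(C)=O)c2c1[C@H](C(=O)OC(C)(C)C)[C@@H](c1ccc(OCc3ccccc3)c(OCc3ccccc3)c1)O2 | intermediate
16 | tert-butyl (2S,3S)-7-acetoxy-2-[3,4-bis(benzyloxy)phenyl]-4-hydroxy-2,3-dihydrobenzofuran-3-carboxylate | Oc1ccc(OC(C)=O)c2c1[C@H](C(=O)OC(C)(C)C)[C@@H](c1ccc(OCc3ccccc3)c(OCc3ccccc3)c1)O2 | intermediate
17 | tert-butyl (2S,3S)-7-acetoxy-2-[3,4-bis(benzyloxy)phenyl]-4-[(trifluoromethylsulfonyl)oxy]-2,3-dihydrobenzofuran-3-carboxylate | O=S(=O)(Oc1ccc(OC(C)=O)c2c1[C@H](C(=O)OC(C)(C)C)[C@@H](c1ccc(OCc3ccccc3)c(OCc3ccccc3)c1)O2)C(F)(F)F | intermediate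
18 | (R)-danshensu, (2R)-3-(3,4-dihydroxyphenyl)-2-hydroxypropanoic acid | O=C(O)[C@H](O)Cc1ccc(O)c(O)c1 | starting material
19 | methyl (2R)-3-(3,4-dihydroxyphenyl)-2-hydroxypropanoate | COC(=O)[C@H](O)Cc1ccc(O)c(O)c1 | intermediate
20 | methyl (2R)-3-[3,4-bis(benzyloxy)phenyl]-2-hydroxypropanoate | COC(=O)[C@H](O)Cc1ccc(OCc2ccccc2)c(OCc2ccccc2)c1 | intermediate
21 | acryloyl chloride | C=CC(=O)Cl | starting material
22 | methyl (2R)-2-(acryloyloxy)-3-[3,4-bis(benzyloxy)phenyl]propanoate | COC(=O)[C@@H](Cc1ccc(OCc2ccccc2)c(OCc2ccccc2)c1)OC(=O)C=C | intermediate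
23 | tert-butyl (2S,3S)-7-acetoxy-2-[3,4-bis(benzyloxy)phenyl]-4-[(E)-3-{[(2R)-3-[3,4-bis(benzyloxy)phenyl]-1-methoxy-1-oxopropan-2-yl]oxy}-3-oxoprop-1-enyl]-2,3-dihydrobenzofuran-3-carboxylate | COC(=O)[C@@H](Cc1ccc(OCc2ccccc2)c(OCc2ccccc2)c1)OC(=O)/C=C/c1ccc(OC(C)=O)c2c1[C@H](C(=O)OC(C)(C)C)[C@@H](c1ccc(OCc3ccccc3)c(OCc3ccccc3)c1)O2 | intermediate
24 | tert-butyl (2S,3S)-2-[3,4-bis(benzyloxy)phenyl]-4-[(E)-3-{[(2R)-3-[3,4-bis(benzyloxy)phenyl]-1-methoxy-1-oxopropan-2-yl]oxy}-3-oxoprop-1-enyl]-7-hydroxy-2,3-dihydrobenzofuran-3-carboxylate | COC(=O)[C@@H](Cc1ccc(OCc2ccccc2)c(OCc2ccccc2)c1)OC(=O)/C=C/c1ccc(O)c2c1[C@H](C(=O)OC(C)(C)C)[C@@H](c1ccc(OCc3ccccc3)c(OCc3ccccc3)c1)O2 | intermediate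
25 | CNP0120702.1, (2S,3S)-2-(3,4-dihydroxyphenyl)-4-[(E)-3-{[(2R)-3-(3,4-dihydroxyphenyl)-1-methoxy-1-oxopropan-2-yl]oxy}-3-oxoprop-1-enyl]-7-hydroxy-2,3-dihydrobenzofuran-3-carboxylic acid | COC(=O)[C@@H](Cc1ccc(O)c(O)c1)OC(=O)/C=C/c1ccc(O)c2c1[C@H](C(=O)O)[C@@H](c1ccc(O)c(O)c1)O2 | target

Total step count: 15.
Longest linear sequence: 12 steps (steps 1–9 and 13–15). The acrylate branch (steps 10–12) joins at step 13.

Steps most likely to fail

**Step 7.** The ketal carbon C7a may aromatize by rupture of C7a–O1 instead of the exocyclic C–O bond. This would proceed by loss or shift of the silyl group, collapse to a C7a carbonyl and tautomerization, and it opens the five-membered ring.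

The fallback makes this opening the planned path and closes the ring again in a separate operation. It sets out from 11 and 12. Cycloadduct 13 is formed as before and then treated with PPTS in wet THF, so that it collapses completely to tert-butyl (2S,3S)-2-{3-acetyl-6-[(tert-butyldimethylsilyl)oxy]-2-hydroxyphenyl}-3-[3,4-bis(benzyloxy)phenyl]-3-hydroxypropanoate F1. In F1 the C4 oxygen is still silylated, so only the C7a phenol is free. Acid-catalysed dehydrative etherification (4-toluenesulfonic acid cat., CH2Cl2/(CF3)2CHOH, 0 °C) through the dialkoxy-stabilized benzylic cation then re-forms O1–C2. The intact C3 centre directs the aryl group trans. The sequence comes back to the route at 14, which buffered fluoride converts into 15.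

**Step 15.** Boron bound at the C7 oxygen can also activate the neighbouring O1–C2 benzylic ether. Ring opening, capture of the C2 cation by the scavenger, or incomplete removal of the four benzyl groups may then compete.

The fallback changes the protecting-group plan so that no Lewis acid is needed at the end. The benzyl groups are removed by hydrogenolysis before the alkene exists. It sets out from 17 and 19.
- Triflate 17 is hydrogenolysed (H2, Pd/C, EtOAc) to the catechol triflate F3.
- Acetylation (Ac2O, pyridine) gives the triacetate triflate F4.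
- Ester 19 is acetylated on the phenols only (Ac2O, K2CO3, acetone, 0 °C) to the diacetate F5.
- Esterification of F5 with 21 (Et3N, CH2Cl2) gives the diacetate acrylate F6.
- The conditions of step 13 join F4 and F6 to the pentaacetate tert-butyl ester F7.
- CF3CO2H in CH2Cl2 removes the tert-butyl group and gives the pentaacetate acid F8. The acetoxy groups make ring C a poor cation donor, so O1–C2 is safe.
- Pyrrolidine in degassed THF at 0 °C cleaves all five aryl acetates by the aminolysis of step 14, and acidic work-up comes back to the route at 25.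

**Step 5.** Slow addition of the hindered lactone enolate to the amide may allow proton exchange to reach C3–H. That enolate expels the lactone carboxylate (Stobbe-type ring opening).

The fallback replaces the acylation by an aldol addition followed by oxidation. It sets out from 8. The enolate (LiN(SiMe3)2, THF, −78 °C) is trapped within minutes by acetaldehyde to give tert-butyl (2S,3S,4R)-2-[3,4-bis(benzyloxy)phenyl]-4-(1-hydroxyethyl)-5-oxooxolane-3-carboxylate F2, with the carbinol centre of no consequence. Dess–Martin periodinane (NaHCO3, CH2Cl2, 0 °C) oxidizes the secondary alcohol and comes back to the route at 10.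

Further compounds
F1 | step 7 | tert-butyl (2S,3S)-2-{3-acetyl-6-[(tert-butyldimethylsilyl)oxy]-2-hydroxyphenyl}-3-[3,4-bis(benzyloxy)phenyl]-3-hydroxypropanoate | CC(=O)c1ccc(O[Si](C)(C)C(C)(C)C)c(c1O)[C@H](C(=O)OC(C)(C)C)[C@H](O)c1ccc(OCc2ccccc2)c(OCc2ccccc2)c1
F2 | step 5 | tert-butyl (2S,3S,4R)-2-[3,4-bis(benzyloxy)phenyl]-4-(1-hydroxyethyl)-5-oxooxolane-3-carboxylate | CC(O)[C@@H]1C(=O)O[C@H](c2ccc(OCc3ccccc3)c(OCc3ccccc3)c2)[C@H]1C(=O)OC(C)(C)C
F3 | step 15 | tert-butyl (2S,3S)-7-acetoxy-2-(3,4-dihydroxyphenyl)-4-[(trifluoromethylsulfonyl)oxy]-2,3-dihydrobenzofuran-3-carboxylate | O=S(=O)(Oc1ccc(OC(C)=O)c2c1[C@H](C(=O)OC(C)(C)C)[C@@H](c1ccc(O)c(O)c1)O2)C(F)(F)F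
F4 | step 15 | tert-butyl (2S,3S)-7-acetoxy-2-(3,4-diacetoxyphenyl)-4-[(trifluoromethylsulfonyl)oxy]-2,3-dihydrobenzofuran-3-carboxylate | O=S(=O)(Oc1ccc(OC(C)=O)c2c1[C@H](C(=O)OC(C)(C)C)[C@@H](c1ccc(OC(C)=O)c(OC(C)=O)c1)O2)C(F)(F)F
F5 | step 15 | methyl (2R)-3-(3,4-diacetoxyphenyl)-2-hydroxypropanoate | COC(=O)[C@H](O)Cc1ccc(OC(C)=O)c(OC(C)=O)c1
F6 | step 15 | methyl (2R)-2-(acryloyloxy)-3-(3,4-diacetoxyphenyl)propanoate | COC(=O)[C@@H](Cc1ccc(OC(C)=O)c(OC(C)=O)c1)OC(=O)C=C
F7 | step 15 | tert-butyl (2S,3S)-7-acetoxy-2-(3,4-diacetoxyphenyl)-4-[(E)-3-{[(2R)-3-(3,4-diacetoxyphenyl)-1-methoxy-1-oxopropan-2-yl]oxy}-3-oxoprop-1-enyl]-2,3-dihydrobenzofuran-3-carboxylate | COC(=O)[C@@H](Cc1ccc(OC(C)=O)c(OC(C)=O)c1)OC(=O)/C=C/c1ccc(OC(C)=O)c2c1[C@H](C(=O)OC(C)(C)C)[C@@H](c1ccc(OC(C)=O)c(OC(C)=O)c1)O2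
F8 | step 15 | (2S,3S)-7-acetoxy-2-(3,4-diacetoxyphenyl)-4-[(E)-3-{[(2R)-3-(3,4-diacetoxyphenyl)-1-methoxy-1-oxopropan-2-yl]oxy}-3-oxoprop-1-enyl]-2,3-dihydrobenzofuran-3-carboxylic acid | COC(=O)[C@@H](Cc1ccc(OC(C)=O)c(OC(C)=O)c1)OC(=O)/C=C/c1ccc(OC(C)=O)c2c1[C@H](C(=O)O)[C@@H](c1ccc(OC(C)=O)c(OC(C)=O)c1)O2
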